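After 90.0 min the alder flask has lost 18.4 % of its starting complex and shows 3.3 % of complex with two exchanged, a reading with a scatter of 0.3 percentage points.

| setting | alder | red | ochre |
|---|---|---|---|
| starting complex | 1.5 M | 1.5 M | 1.5 M |
| incoming ligand | 0.62 equiv | 2.00 equiv | 0.500 equiv |
| remark | run made earlier |  |  |
| time |  | 3.0 h | 3.0 h |

- alder (time / min: complex with two exchanged / %, complex with one exchanged / %, starting complex / %): 8.00: 0, 2.8, 97.6; 15.0: 0.7, 4.4, 96.2; 25.0: 0.2, 6.1, 93.5; 50.0: 1.5, 10.6, 88.4; 90.0: 3.3, 15.2, 81.6

(readings scatter by 0.3 percentage points)

- which of these holds the largest part of the starting complex at the end of red (starting complex / complex with two exchanged / complex with one exchanged / complex with three exchanged)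
- which of these holds the largest part of the starting complex at the end of ochre (starting complex / complex with two exchanged / complex with one exchanged / complex with three exchanged)
- complex with two exchanged at the end of ochre, in percent of the starting complex charged

- no earlier run changes the charge of incoming ligand; that part of a forecast is a guess

Complex with two exchanged is a second generation, so while the loss is small it should grow with the square of the fraction lost. That quotient reads 0.975 from the last alder readings: this second-generation ratio should carry neither time nor ligand charge, provided both steps answer to the ligand alike, which is a guess.

The bench rule for the fraction lost is pseudo-first-order: scaling with ligand charge times time, alder predicts 29.7 % for ochre. Its border is a ratio: at one ligand per exchange, the last alder readings put 0.352 of the ligand charge as spent, about a third, so a constant ligand is a poor assumption there.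

The correction uses mean ligand, halfway between charge and end, which is 0.511 equiv in alder. In ochre, a trial loss of 25.0 % leaves a mean of 0.345 equiv. Scaling the logarithm of the remainder returns 24.0 % lost, near the trial, and the ratio turns this into 5.61 % of complex with two exchanged.

The forecast, calling its ligand order “inferred, not tested”, named complex with two exchanged for red and starting complex for ochre and put n at 5.5 %, just below this reckoning.

The simulation gives complex with two exchanged at the end of red, at 38.7 %, starting complex at the end of ochre, at 76.2 %, and 4.89 % for n.

    starting complex + incoming ligand ⇌ leaving ligand + complex with one exchanged (K = 1.20, k = 0.00300 /M/min)
    complex with one exchanged + incoming ligand ⇌ leaving ligand + complex with two exchanged (K = 0.590, k = 0.00510 /M/min)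
    complex with two exchanged + incoming ligand ⇌ leaving ligand + complex with three exchanged (K = 6.30, k = 2.40 × 10⁻⁴ /M/min)
    leaving ligand → by-product carried off (k = 0.140 /min)

Ochre has lost 23.8 % of its starting complex, which the alder ratio turns into 5.53 % against the 4.89 % found. The neighbour with 0.38 M of starting complex, equivalents and time held, stands at a quarter of the ochre concentration and keeps 91.2 % of its starting complex. Its loss of 8.84 % gives 0.762 % by the same ratio, and that flask holds 0.668 % of complex with two exchanged.

Readings and results are calculated for an exercise; the scatter is artificial.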